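Ring A of the isoquinoline bears two adjacent carbon substituents: the naphthyl group on C5 and the C4 methylene on C4a, with the C6 methoxy group flanking C5 on the other side. Both bonds, C4a–C4 and C5–C1', are disconnected together. One palladium/norbornene (Catellani) reaction alkylates the single free ortho C–H of 1-iodo-2,4-dimethoxybenzene with an (S)-2-methyl-N-sulfonylaziridine and then arylates the former C–I carbon with a 4,5-dimethoxy-7-methyl-1-naphthylboronate. The precursor set is therefore three simple pieces, and C3 is bought with L-alaninol. Ring B is closed later at the activated C8a (Bischler–Napieralski), and cis-selective hydride reduction sets C1.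

Key step: step 7

Assumption: the SMILES fixes C1 as R and C3 as S (the 1,3-cis series) but not the sense of the hindered, rotationally stable C5–C1' axis. The axis is therefore left uncontrolled, everything from the key step onwards is carried as a pair of atropisomers sharing the drawn SMILES, and the pair can be separated by chromatography at the target stage if one axial isomer is wanted.

Numbering: isoquinoline numbering is used for ring A (C4a, C5–C8, C8a) and ring B (C1, N2, C3, C4). C1' is the naphthalene carbon bound to C5.

Design remarks:
- **Bromine placement.** The bromine that later becomes boron is introduced while the oxygen of the methyl-bearing naphthalene ring is an acetate. The corresponding dimethyl ether should be most nucleophilic in the wrong ring, para to OMe and ortho to CH3.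
- **Tosyl group.** It is kept for the key step, where N-tosylaziridines have the closest precedent. It is removed only after N-acetylation, when the N–S bond yields to a mild one-electron reductant and the naphthalene never meets dissolving-metal conditions.

Step 1
Reactants: 1 L-alaninol
Product: 3 (S)-2-methyl-1-tosylaziridine, via N,O-ditosyl-L-alaninol 2 (not isolated)
Conditions: TsCl (2.3 equiv), KOH, CH2Cl2–H2O, rt
Reagents that add atoms: 4-toluenesulfonyl chloride, Cc1ccc(cc1)S(=O)(=O)Cl
Why: Sulfonylation of N and O followed by base-induced 3-exo-tet closure (Wenker-type aziridine synthesis) displaces only the primary tosylate, so the stereocentre that becomes C3 keeps its (S) configuration.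

Step 2
Reactants: 4 3-methoxy-2-(trimethylsilyl)phenyl triflate; 5 acetylacetone (excess)
Product: 7 1-(2-acetyl-3-methoxyphenyl)propan-2-one, via 3-methoxybenzyne 6 (not isolated)
Conditions: CsF (2.5 equiv), MeCN, 80 °C
Reagents that add atoms: none
Why: Aryne acyl-alkylation (formal insertion into the C–C σ-bond of a 1,3-dicarbonyl compound), in which the acetylacetonate carbon adds to the aryne carbon remote from OMe and the aryl anion beside OMe attacks an acetyl C=O to give a benzocyclobutenoxide that fragments, placing the acetyl group next to OMe and the acetonyl group on its other side.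

Step 3
Reactants: 7 1-(2-acetyl-3-methoxyphenyl)propan-2-one
Product: 9 8-methoxy-3-methylnaphthalen-1-yl acetate, via 8-methoxy-3-methylnaphthalen-1-ol 8 (not isolated)
Conditions: KOt-Bu (2.2 equiv), THF–t-BuOH, 0 °C to rt; then Ac2O (4 equiv), 0 °C to rt
Reagents that add atoms: acetic anhydride, CC(=O)OC(C)=O
Why: Intramolecular aldol condensation with aromatisation, in which under equilibrating base the enolate of the aryl methyl ketone attacks the unhindered aliphatic ketone (the doubly ortho-substituted aryl ketone is a poor acceptor), loss of water gives the 1-naphtholate, and O-acylation traps it as the ester that steers step 4.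

Step 4
Reactants: 9 8-methoxy-3-methylnaphthalen-1-yl acetate
Product: 10 5-bromo-8-methoxy-3-methylnaphthalen-1-yl acetate
Conditions: NBS (1.0 equiv), MeCN, 0 °C to rt, dark
Reagents that add atoms: N-bromosuccinimide, O=C1CCC(=O)N1Br
Why: Electrophilic aromatic bromination, in which the weakly donating acetate leaves the methoxy-bearing ring far more nucleophilic, so bromine should enter its α-position para to OMe (C5) rather than C4 of the methyl-bearing ring, where the dimethyl ether would be expected to react.

Step 5
Reactants: 10 5-bromo-8-methoxy-3-methylnaphthalen-1-yl acetate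
Product: 12 1-bromo-4,5-dimethoxy-7-methylnaphthalene, via 5-bromo-8-methoxy-3-methylnaphthalen-1-ol 11 (not isolated)
Conditions: K2CO3, MeOH, rt; evaporate; then MeI, DMF, rt
Reagents that add atoms: iodomethane, CI
Why: Carbonate-catalysed transesterification frees the naphthol and Williamson ether synthesis methylates it, the aryl bromide being inert to both operations.

Step 6
Reactants: 12 1-bromo-4,5-dimethoxy-7-methylnaphthalene
Product: 13 2-(4,5-dimethoxy-7-methylnaphthalen-1-yl)-4,4,5,5-tetramethyl-1,3,2-dioxaborolane
Conditions: B2pin2, PdCl2(dppf) (5 mol %), KOAc, 1,4-dioxane, 90 °C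
Reagents that add atoms: bis(pinacolato)diboron, CC1(C)OB(OC1(C)C)B1OC(C)(C)C(C)(C)O1
Why: Miyaura borylation of an aryl bromide, with KOAc as a base too weak to start Suzuki homocoupling of the product.

Step 7
Reactants: 14 1-iodo-2,4-dimethoxybenzene; 3 (S)-2-methyl-1-tosylaziridine; 13 2-(4,5-dimethoxy-7-methylnaphthalen-1-yl)-4,4,5,5-tetramethyl-1,3,2-dioxaborolane
Product: 15 (S)-N-tosyl-1-[3,5-dimethoxy-2-(4,5-dimethoxy-7-methylnaphthalen-1-yl)phenyl]propan-2-amine
Conditions: Pd(OAc)2 (10 mol %), PPh3 (25 mol %), norbornene (2 equiv), K2CO3 (3 equiv), 13 (1.5 equiv), 3 (1.3 equiv, in portions), MeCN–H2O 20:1, 80 °C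
Reagents that add atoms: none
Why: Proposed new method: oxidative addition of 14 to zerovalent palladium, syn-carbopalladation of norbornene and cyclopalladation at the one free ortho C–H build a five-membered aryl–norbornyl palladacycle, which attacks 3 at its unsubstituted CH2 in an SN2-like oxidative addition to tetravalent palladium, so that reductive elimination makes C4a–C4 and never touches the stereocentre that becomes C3. The aryl ring now has both ortho positions filled, norbornene is expelled by β-carbon elimination, and the divalent arylpalladium species transmetalates with 13 (activated by carbonate and water) and reductively eliminates to make C5–C1'. The closest known reaction types are the Catellani ortho-alkylation with N-sulfonylaziridines that ends in a Heck reaction and the Catellani ortho-alkylation with alkyl halides that ends in a Suzuki coupling; new here are their combination and a hindered 1-naphthylboronate as the terminating partner. No ring closes and no stereocentre forms, while the new hindered C5–C1' axis arises without control. Site selectivity comes from 14 itself, whose C2 methoxy group blocks one ortho position, leaves a single C–H for a single alkylation and supplies the ortho substituent that forces norbornene out after that alkylation. Chemoselectivity is needed twice: premature biaryl coupling is held back because norbornene insertion is fast and transmetalation of the bulky boronate is slow, and N-arylation to an indoline at the end is held back by surplus 13, by PPh3 as a ligand that is poor at C–N reductive elimination and by the aqueous carbonate/bicarbonate buffer that keeps the weakly nucleophilic sulfonamide largely protonated.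

Step 8
Reactants: 15 (S)-N-tosyl-1-[3,5-dimethoxy-2-(4,5-dimethoxy-7-methylnaphthalen-1-yl)phenyl]propan-2-amine
Product: 16 N-{(2S)-1-[3,5-dimethoxy-2-(4,5-dimethoxy-7-methylnaphthalen-1-yl)phenyl]propan-2-yl}-N-tosylacetamide
Conditions: Ac2O, Et3N, DMAP (cat.), CH2Cl2, rt to reflux
Reagents that add atoms: acetic anhydride, CC(=O)OC(C)=O
Why: DMAP-catalysed N-acylation of a sulfonamide installs the acetyl group that the ring closure needs anyway and turns the robust sulfonamide into an N-acylsulfonamide whose N–S bond is far easier to reduce.

Step 9
Reactants: 16 N-{(2S)-1-[3,5-dimethoxy-2-(4,5-dimethoxy-7-methylnaphthalen-1-yl)phenyl]propan-2-yl}-N-tosylacetamide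
Product: 17 N-{(2S)-1-[3,5-dimethoxy-2-(4,5-dimethoxy-7-methylnaphthalen-1-yl)phenyl]propan-2-yl}acetamide
Conditions: SmI2 (3 equiv), THF, rt; then aq. NaHCO3
Reagents that add atoms: none
Why: Reductive desulfonylation of an N-acylsulfonamide by single-electron transfer from SmI2 breaks the N–S bond under conditions too mild to reduce the naphthalene or cleave aryl methyl ethers.

Step 10
Reactants: 17 N-{(2S)-1-[3,5-dimethoxy-2-(4,5-dimethoxy-7-methylnaphthalen-1-yl)phenyl]propan-2-yl}acetamide
Product: 18 (3S)-5-(4,5-dimethoxy-7-methylnaphthalen-1-yl)-6,8-dimethoxy-1,3-dimethyl-3,4-dihydroisoquinoline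
Conditions: POCl3, MeCN, reflux; then aq. NH3
Reagents that add atoms: none
Why: Bischler–Napieralski cyclodehydration, in which the activated imidoyl/nitrilium carbon attacks the only free position ortho to the side chain, C8a, which is ortho to the C8 and para to the C6 methoxy group, closing six-membered ring B without involving C3.

Step 11
Reactants: 18 (3S)-5-(4,5-dimethoxy-7-methylnaphthalen-1-yl)-6,8-dimethoxy-1,3-dimethyl-3,4-dihydroisoquinoline
Product: 20 (1R,3S)-5-(4,5-dimethoxy-7-methylnaphthalen-1-yl)-6,8-dimethoxy-1,2,3-trimethyl-1,2,3,4-tetrahydroisoquinoline, via (1R,3S)-NH-tetrahydroisoquinoline 19 (not isolated)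
Conditions: NaBH4, MeOH, 0 °C; then 37 % aq. HCHO, rt; then NaBH4, 0 °C to rt
Reagents that add atoms: formaldehyde, C=O
Why: Borohydride reduction of the cyclic imine should deliver hydride to C1 from the face opposite the C3 methyl group, which puts both methyl groups on the same side (1,3-cis, hence 1R from 3S), and reductive amination with formaldehyde then methylates N2 without touching either stereocentre.

Compound list
1 | L-alaninol, (S)-2-aminopropan-1-ol | C[C@H](N)CO | starting material
2 | N,O-ditosyl-L-alaninol, (S)-2-(tosylamino)propyl tosylate | C[C@H](NS(=O)(=O)c1ccc(C)cc1)COS(=O)(=O)c1ccc(C)cc1 | intermediate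
3 | (S)-2-methyl-1-tosylaziridine | C[C@H]1CN1S(=O)(=O)c1ccc(C)cc1 | intermediate
4 | 3-methoxy-2-(trimethylsilyl)phenyl triflate | COc1cccc(OS(=O)(=O)C(F)(F)F)c1[Si](C)(C)C | starting material
5 | acetylacetone | CC(=O)CC(C)=O | starting material
6 | 3-methoxybenzyne | COC1=CC=CC#C1 | intermediate
7 | 1-(2-acetyl-3-methoxyphenyl)propan-2-one | COc1cccc(CC(C)=O)c1C(C)=O | intermediate
8 | 8-methoxy-3-methylnaphthalen-1-ol | COc1cccc2cc(C)cc(O)c12 | intermediate
9 | 8-methoxy-3-methylnaphthalen-1-yl acetate | COc1cccc2cc(C)cc(OC(C)=O)c12 | intermediate
10 | 5-bromo-8-methoxy-3-methylnaphthalen-1-yl acetate | COc1ccc(Br)c2cc(C)cc(OC(C)=O)c12 | intermediate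
11 | 5-bromo-8-methoxy-3-methylnaphthalen-1-ol | COc1ccc(Br)c2cc(C)cc(O)c12 | intermediate
12 | 1-bromo-4,5-dimethoxy-7-methylnaphthalene | COc1ccc(Br)c2cc(C)cc(OC)c12 | intermediate
13 | 2-(4,5-dimethoxy-7-methylnaphthalen-1-yl)-4,4,5,5-tetramethyl-1,3,2-dioxaborolane | COc1ccc(B2OC(C)(C)C(C)(C)O2)c2cc(C)cc(OC)c12 | intermediate
14 | 1-iodo-2,4-dimethoxybenzene | COc1ccc(I)c(OC)c1 | starting material
15 | (S)-N-tosyl-1-[3,5-dimethoxy-2-(4,5-dimethoxy-7-methylnaphthalen-1-yl)phenyl]propan-2-amine | COc1cc(OC)cc(C[C@H](C)NS(=O)(=O)c2ccc(C)cc2)c1-c1ccc(OC)c2c(OC)cc(C)cc12 | intermediate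
16 | N-{(2S)-1-[3,5-dimethoxy-2-(4,5-dimethoxy-7-methylnaphthalen-1-yl)phenyl]propan-2-yl}-N-tosylacetamide | COc1cc(OC)cc(C[C@H](C)N(C(C)=O)S(=O)(=O)c2ccc(C)cc2)c1-c1ccc(OC)c2c(OC)cc(C)cc12 | intermediate
17 | N-{(2S)-1-[3,5-dimethoxy-2-(4,5-dimethoxy-7-methylnaphthalen-1-yl)phenyl]propan-2-yl}acetamide | COc1cc(OC)cc(C[C@H](C)NC(C)=O)c1-c1ccc(OC)c2c(OC)cc(C)cc12 | intermediate
18 | (3S)-5-(4,5-dimethoxy-7-methylnaphthalen-1-yl)-6,8-dimethoxy-1,3-dimethyl-3,4-dihydroisoquinoline | COc1cc(OC)c2c(c1-c1ccc(OC)c3c(OC)cc(C)cc13)C[C@H](C)N=C2C | intermediate
19 | (1R,3S)-5-(4,5-dimethoxy-7-methylnaphthalen-1-yl)-6,8-dimethoxy-1,3-dimethyl-1,2,3,4-tetrahydroisoquinoline | COc1cc(OC)c2c(c1-c1ccc(OC)c3c(OC)cc(C)cc13)C[C@H](C)N[C@@H]2C | intermediate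
20 | (1R,3S)-5-(4,5-dimethoxy-7-methylnaphthalen-1-yl)-6,8-dimethoxy-1,2,3-trimethyl-1,2,3,4-tetrahydroisoquinoline | COc1cc(OC)c2c(c1-c1ccc(OC)c3c(OC)cc(C)cc13)C[C@H](C)N(C)[C@@H]2C | target

Total step count: 11 steps.
Longest linear sequence: 10 steps (steps 2 to 11, from 4 to 20).

Steps most likely to fail

Step 7. Transmetalation of the bulky, electron-rich boronate may be too slow. The arylpalladium species would then be lost to intramolecular C–N bond formation or protonolysis, the boronate would suffer protodeboronation, and surplus aziridine would alkylate the sulfonamide nitrogen of the product. The fallback makes the two bonds one after the other with known chemistry; it sets out from 3 and comes back at 15. CuI-catalysed ring opening of 3 at its CH2 with commercial 3,5-dimethoxyphenylmagnesium bromide (COc1cc(OC)cc([Mg]Br)c1; THF, −20 °C to rt) gives (S)-N-[1-(3,5-dimethoxyphenyl)propan-2-yl]-4-methylbenzenesulfonamide F1. Iodination with NIS in MeCN should occur at one of the two equivalent positions ortho to the side chain and para to a methoxy group, giving (S)-N-[1-(2-iodo-3,5-dimethoxyphenyl)propan-2-yl]-4-methylbenzenesulfonamide F2. A separate Suzuki–Miyaura coupling of F2 with 13 (Pd(PPh3)4, K3PO4, toluene–H2O, 100 °C) gives 15.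

Step 2. The insertion may be eroded by plain α-arylation without acyl transfer, by further arylation of the acidic benzylic methylene of the product, and by uncontrolled onward aldol reaction in the fluoride medium. The fallback replaces aryne chemistry by a copper-catalysed Hurtley-type C-arylation; it sets out from 5 and comes back at 7. Compound 5 and commercial 1-(2-bromo-6-methoxyphenyl)ethanone (COc1cccc(Br)c1C(C)=O) with CuI and K3PO4 in DMSO at 90 °C give 3-(2-acetyl-3-methoxyphenyl)pentane-2,4-dione F3. Under the same conditions F3 loses one acetyl group by retro-Claisen cleavage to give 7.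

Step 9. Electron transfer to the hindered N-acylsulfonamide may be sluggish, or the acetyl group may be lost by solvolysis, which would return the sulfonamide. The fallback reverses the order of events; it sets out from 15 and comes back at 17. Sodium naphthalenide (NaC10H8) in DME at −78 °C, added until its colour just persists, cleaves the free sulfonamide. This gives (S)-1-[3,5-dimethoxy-2-(4,5-dimethoxy-7-methylnaphthalen-1-yl)phenyl]propan-2-amine F4, which is freed from naphthalene by acid–base extraction. Ac2O and Et3N in CH2Cl2 then give 17.

Further compounds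
F1 | step 7 | (S)-N-[1-(3,5-dimethoxyphenyl)propan-2-yl]-4-methylbenzenesulfonamide | COc1cc(OC)cc(C[C@H](C)NS(=O)(=O)c2ccc(C)cc2)c1
F2 | step 7 | (S)-N-[1-(2-iodo-3,5-dimethoxyphenyl)propan-2-yl]-4-methylbenzenesulfonamide | COc1cc(OC)cc(C[C@H](C)NS(=O)(=O)c2ccc(C)cc2)c1I
F3 | step 2 | 3-(2-acetyl-3-methoxyphenyl)pentane-2,4-dione | COc1cccc(C(C(C)=O)C(C)=O)c1C(C)=O
F4 | step 9 | (S)-1-[3,5-dimethoxy-2-(4,5-dimethoxy-7-methylnaphthalen-1-yl)phenyl]propan-2-amine | COc1cc(OC)cc(C[C@H](C)N)c1-c1ccc(OC)c2c(OC)cc(C)cc12
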